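The earlier runs and the new flask are simulated for an exercise; scatter was added.

Thursday's G climbs from 39.0 % to 40.4 % between 1.50 min and 2.50 min while D falls from 24.8 % to 11.4 %, and Saturday's G reads 19.7 % at 1.00 min and 17.8 % at 2.50 min while D falls from 13.6 % to 5.1 %, so G looks to be lost as well as made, and you can size that loss by hand.

| flask | D | remark | time |
|---|---|---|---|
| Thursday's | 0.38 M | run made earlier |  |
| Tuesday's | 0.97 M | run made earlier |  |
| Saturday's | 2.7 M | run made earlier |  |
| violet | 3.0 M |  | 5.0 min |
| teal | 1.0 M |  | 5.0 min |
| grey | 1.5 M |  | 5.0 min |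
| ochre | 0.30 M |  | 5.0 min |

| run | time / min | G / % | D / % |
|---|---|---|---|
| Thursday's | 0.333 | 17.3 | 69.5 |
| Thursday's | 0.833 | 30.7 | 43.2 |
| Thursday's | 1.50 | 39.0 | 24.8 |
| Thursday's | 2.50 | 40.4 | 11.4 |
| Tuesday's | 0.667 | 23.2 | 37.8 |
| Tuesday's | 1.33 | 29.7 | 16.0 |
| Tuesday's | 2.00 | 29.9 | 11.9 |
| Tuesday's | 2.50 | 30.2 | 7.8 |
| Saturday's | 0.200 | 8.3 | 50.3 |
| Saturday's | 0.500 | 15.4 | 27.7 |
| Saturday's | 1.00 | 19.7 | 13.6 |
| Saturday's | 2.50 | 17.8 | 5.1 |

(standard deviation of a reading: 1 percentage point)

- a reading or a percentage of G counts all its forms, free or not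

- all flasks from highest to lowest amount of G, in percent of the D charged, at 5.0 min (violet / teal / grey / ochre)
- the amount of G, in percent of the D charged of the flask you put first, at 5.0 min
- the amount of G, in percent of the D charged of the flask you put last, at 5.0 min

Replace each curve by its mean. Over Thursday's first reading, where G reaches 17.3 % and its loss is neglected, G formed divided by mean D and time gives a making constant of 0.613 min⁻¹. Over Thursday's last stretch, that constant times the arithmetic mean of D, less G's observed gain, divided by mean G, reads 0.244 min⁻¹. The weak link is that mean: D's curve bows below its chord. Reforged with the logarithmic mean of D, 17.2 %, which is lower than the arithmetic mean, the reading becomes 0.231 min⁻¹: the apparent first-order loss constant of G.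

From 2.50 min to 5.0 min, G already present keeps a fraction 0.561 of itself. Thursday's D fell at 0.777 min⁻¹ over that last stretch. Taking that rate onward, you reckon a fraction 0.789 of the D left to become G, and with that G decayed over the mean life of D, each point of D left is worth 0.586 of a point of G. Carried forward to 5.0 min, Thursday's run gives 29.4 %, Tuesday's 21.5 % and Saturday's 13.0 %. Your reckoning therefore has G falling as the charge rises, with ochre a little above Thursday's figure, teal near Tuesday's, grey below teal and violet a little below Saturday's.

The forecast has ochre > teal > grey > violet, with 28 % for ochre and 12 % for violet, on the ground that “dilute flasks give better yields”. Its order is yours.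

The flasks give ochre > teal > grey > violet, with 30.9 % for ochre and 11.1 % for violet.

    D → G (k = 0.0106 s⁻¹)
    2 D → X (k = 0.0119 M⁻¹ s⁻¹)
    D + G → Z (k = 5.06 × 10⁻⁴ M⁻¹ s⁻¹)
    E ⇌ G, rate k4*(cs4 - [G]) while solid is left; crystals form when [G] > cs4 (solubility = 0.760 M, k = 1.39 s⁻¹)
    G → Q (k = 0.00396 s⁻¹)

Violet holds 17.4 % of G and 3.12 % of D at 2.50 min. The same loss constant and worth of D carry that to 11.6 % at 5.0 min, against 11.1 % in the flask. The neighbouring flask is violet read earlier, at 3.0 min, where D stands at 2.13 %. Decaying violet's G over that short stretch and adding the fraction 0.789 of the D consumed gives 16.3 %. That neighbouring flask holds 16.2 % of G.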